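# Design of a total synthesis of the target

## The problem

The target (22) is a linear chain of four hydroxy acids joined head to tail by three esters. An (S)-3-hydroxybutanoate caps an (R)-3-hydroxybutanoate, which acylates the side-chain oxygen of a 2,4-dihydroxy-6-[(R)-2-hydroxypropyl]benzoate, whose ring carboxyl in turn esterifies O-3 of (R)-3,4-dihydroxybutanoic acid. The chain must be assembled by acylation at secondary carbinol oxygens without breaking a C–O bond at any stereocentre, and the order of the units has to be fixed by protecting groups, because two units differ only in configuration. The four stereocentres are isolated CH–O carbons at least four bonds apart, so none can direct another; each must arrive with its configuration set and be kept. The hardest bond is the benzoate ester: its carbonyl sits between the C2 hydroxyl and the C6 side chain, and the alcohol is secondary and carries a β-ester, so activating the benzoic acid is slow and the alcohol tolerates no strong base. The molecule is fragile in several ways: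

- each 3-acyloxy ester can lose carboxylate by β-elimination;
- the free primary hydroxyl next to the aroyloxy group invites 1,2-acyl shift and γ-lactone formation with the free acid;
- a free side-chain hydroxyl can attack the aryl ester to close a six-membered lactone.

The last step should therefore be neutral. The ring pattern opens a short route: C1 and C6 carry carbon, C2 and C4 oxygen, C3 and C5 hydrogen, so the ring carbons are in turn the methylene and carbonyl carbons of a 3,5,7-trioxo ester whose C2 and C7 become ring atoms C1 and C6. Both the ring bond C1–C6 and the hindered ester C–O bond can thus come from an open chain, the ester through a ketene instead of an activated benzoic acid.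

## Retrosynthesis

**22 to 21.** The four O–CH2Ph bonds are cut: the benzyl ester, the primary ether, the aryl ether at C4 and the ether on the terminal hydroxyl. One neutral hydrogenolysis then releases every sensitive function at once, which is preferable to any end game using acid, base or fluoride on the free hydroxy acid. Compound 21 is no smaller, but it has no free acid or aliphatic hydroxyl and can be handled. The forward step must cleave aryl, alkyl and ester benzyl groups without touching three ester links.

**21 to 20 and 15.** The ester C–O bond between the side-chain oxygen and the inner butanoyl carbonyl is cut. Cutting between the two butanoate units instead would mean linear growth on the most valuable intermediate. Cutting the aryl ester would bring back the hindered benzoic acid. This cut gives two halves of similar size; the carboxyl of 15 is unhindered and the hydroxyl of 20 is secondary but open. The forward acylation must spare the hydrogen-bonded 2-hydroxyl and must not eliminate the 3-acyloxy group of activated 15.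

**20 to 19 to 18.** Two protecting-group bonds are cut: O–Si on the side chain and O–benzyl on the C4 phenol. The C4 phenol would compete in the acylation, and benzyl is chosen because it leaves in the last step at no extra cost. The silyl ether is kept until after the basic benzylation, because it prevents the side-chain oxygen from attacking the aryl ester. Compound 18 carries two free phenols and is the direct product of the ring-forming step.

**18 to 6 and 9, through 17 and 16.** This is the central cut: the ring bond C1–C6 and the benzoate C–O bond. Trioxo ester 17 is the open form of the ring, and it comes from alcohol 9 and acylketene 16, which is dioxinone 6 after cycloreversion. The neighbouring cuts are worse. Esterifying a 2,6-disubstituted benzoic acid with 9 needs forcing activation or base, and a Mitsunobu reaction would invert 9. Substituting a preformed arene needs separate steps for the carboxyl and the side chain. Here the arene is replaced by a chain built from two-carbon units, and 9 is a small protected hydroxy ester. The forward reaction must trap the ketene faster than it cyclises and must close the chain carbon-to-carbon under base too weak to eliminate the silyloxy group.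

**6 to 5 and 3; 5 to 4; 3 to 2 to 1.** The C–C bond between the outer ketone carbonyl and the neighbouring methylene of 6 is cut, giving keto-dioxinone 5 as dianion and Weinreb amide 3. A second cut at the acetyl carbonyl reduces 5 to commercial dioxinone 4. These two acylations follow the polarity of the chain, and the Weinreb amide holds its tetrahedral adduct so the product diketone never meets the dianion. Amide 3 comes from pool ester 1 by silylation (2) and aminolysis, so the side-chain stereocentre is bought.

**9 to 8 to 7.** The benzyl ester is exchanged back to an ethyl ester (8), and the carbinol C–H bond is cut to give achiral keto ester 7, which already carries the benzyl ether. Setting this centre by reagent-controlled hydrogenation avoids differentiating the two hydroxyls of a dihydroxybutanoate, which is prone to lactonise. The forward step must deliver high enantioselectivity on a ketone flanked by an ether oxygen.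

**15 to 14 to 12 and 13; 12 to 11 to 10.** The ester between the two butanoate units is cut. The tert-butyl ester of 13 is orthogonal to the benzyl ether of 12, so acidolysis of 14 frees the carboxyl of 15 without touching the inner ester. Acid 12 comes from pool ester 10 by acid-catalysed benzylation (11) and saponification. Both stereocentres are bought, and their order is fixed by construction.

## Roads not taken

**Alternative 1:** The cut removes the two CH(CH3)–O bonds of the dibutanoate part. The (S)-hydroxybutanoyl-(R)-oxybutanoyl unit is the ring-opened form of the meso diolide A2. A2 would come from trans-2,5-dimethylcyclohexane-1,4-dione A1 by two peracid oxygen insertions (Baeyer–Villiger), each with migration of the methyl-bearing carbon and retention.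

- Merits: A1 is achiral; both butanoate units and the free terminal hydroxyl would arrive in one acylation of an alcohol such as 20, with no terminal protecting group and no carboxyl activation.
- Weak points: A2 has two enantiotopic carbonyls, and 20 must open the one that places the (R) carbon next to the aryl side chain. The stereocentre of 20 is five bonds from the reacting carbonyl, so substrate control is unlikely, and no catalyst for desymmetrising such an eight-membered diolide is established. Opening also needs a nucleophilic catalyst or alkoxide, which invites β-elimination, and the product hydroxyl can open a second A2. The second insertion takes place in a keto lactone, where the migration preference is less secure. The benzoate problem is untouched.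
- Comparison: if the desymmetrisation worked, this road would be shorter than the four steps spent on 15 and would save one benzyl ether. The chosen plan sets against this that each butanoate centre is bought and that the order of the (S) and (R) units is fixed by construction, not by a selectivity.

**Alternative 2:** The cut is at the aryl–carbonyl bond (C1) and the aryl–CH2 bond (C6) of a preformed benzene ring. An alkyllithium (n-butyllithium) releases the aryne from the iodo triflate A3. The aryne adds the ketene silyl acetal A4 in a [2+2] cycloaddition, and work-up gives the benzocyclobutenone A5. An alkoxide would then open the four-membered ketone at the carbonyl to give the 2-alkylbenzoate.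

- Merits: the alkoxy group next to the triple bond directs the nucleophilic carbon to the remote aryne carbon, so regiochemistry is reliable. Both ring substituents arrive in one step, and the phenols are benzyl ethers from the start, which saves the phenol protection the chosen plan needs.
- Weak points: the ester bond would form by attack of the alkoxide of a β-hydroxy ester such as 9 on A5, and 9 does not survive as an alkoxide (retro-aldol cleavage, elimination). The ring opening passes through a benzylic carbanion β to the silyloxy group, which can expel silanolate to give a styrene. A3 needs several steps of its own.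
- Comparison: this road is equal or better in ring regiocontrol and in phenol protecting-group economy. It is weaker at the ester C–O bond, which the chosen plan forms at neutral pH from a ketene.

**Alternative 3:** The cut removes the CH2–C(=O) bond and the ester C–O bond of the inner butanoate. Under carbon monoxide with Co2(CO)8 and 3-hydroxypyridine, tetracarbonylcobaltate opens (R)-2-methyloxirane A7 at its CH2 carbon, CO inserts, and the arylpropanol A6 cleaves the acylcobalt to give the hydroxy ester A8.

- Merits: full atom economy; the stereocentre comes untouched from a cheap epoxide; the new hydroxyl is free for the next unit; the butanoate needs no protecting group or activation.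
- Weak points: known alkoxycarbonylations of epoxides use the alcohol in large excess, whereas here A6 is the limiting partner, and the hydroxyl of A8 is an equally good nucleophile, so oligomerisation threatens. More seriously, A6 has no ring carboxyl. It would have to be introduced later by formylation and oxidation ortho to the side chain, in the presence of the ester chain, and the resulting 2,6-disubstituted benzoic acid would then have to be esterified with 9 by classical activation.
- Comparison: for the two butanoate ester bonds this road is shorter than the chosen plan. The chosen plan sets against this that ring and benzoate ester are solved together in one operation, and that the dibutanoate is attached by a single well-precedented acylation.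

Key step: step 11

## Route

Remark on the chemistry: 5, 6 and 17 are drawn in their keto forms although they should exist largely as enols; 7 and 13 are taken to be catalogue compounds.

Step 1
Reactants: 1 methyl (R)-3-hydroxybutanoate
Product: 2 methyl (R)-3-(triethylsilyloxy)butanoate
Conditions: TESCl, imidazole, CH2Cl2, 0 °C to rt
Reagents that add atoms: chlorotriethylsilane, CC[Si](Cl)(CC)CC
Why: Silylation of a secondary alcohol with a silyl chloride and imidazole; the stereocentre is not involved and stays (R). The triethylsilyl ether should survive the amide bases, the thermolysis and the carbonate treatments ahead, and is later cleaved by buffered fluoride that spares all esters.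

Step 2
Reactants: 2 methyl (R)-3-(triethylsilyloxy)butanoate
Product: 3 (R)-N-methoxy-N-methyl-3-(triethylsilyloxy)butanamide
Conditions: MeNH(OMe)·HCl, iPrMgCl, THF, −20 to 0 °C
Reagents that add atoms: N,O-dimethylhydroxylamine hydrochloride, CNOC.Cl
Why: Weinreb amide synthesis by aminolysis of the methyl ester with the chloromagnesium amide made in the flask; at low temperature the β-silyloxy ester should not eliminate. The N-methoxy-N-methyl amide is needed in step 4 because its tetrahedral adduct is stable until work-up.

Step 3
Reactants: 4 2,2,6-trimethyl-4H-1,3-dioxin-4-one
Product: 5 2,2-dimethyl-6-(2-oxopropyl)-4H-1,3-dioxin-4-one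
Conditions: LiN(SiMe3)2 (2 equiv), THF, −78 °C; AcCl (1 equiv), −78 °C; 1 M HCl
Reagents that add atoms: acetyl chloride, CC(Cl)=O
Why: Deprotonation of the 6-methyl group gives the extended enolate of the dioxinone, which is C-acylated at its terminus by the acid chloride (vinylogous Claisen condensation). The second equivalent of base converts the more acidic β-keto product into its enolate and so prevents a second acylation.

Step 4
Reactants: 5 2,2-dimethyl-6-(2-oxopropyl)-4H-1,3-dioxin-4-one; 3 (R)-N-methoxy-N-methyl-3-(triethylsilyloxy)butanamide
Product: 6 (R)-2,2-dimethyl-6-[2,4-dioxo-6-(triethylsilyloxy)heptyl]-4H-1,3-dioxin-4-one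
Conditions: LiN(iPr)2 (2.2 equiv), THF, −78 °C; then 3, −78 to −40 °C; AcOH
Reagents that add atoms: none
Why: Two equivalents of amide base convert 5 into its dianion (first the doubly activated methylene, then the terminal methyl), which reacts at the more basic terminal carbon with the Weinreb amide in a crossed Claisen condensation. The chelated tetrahedral adduct holds until the mild acid quench, so the 1,3-diketone is not exposed to base and the silyloxy group should not be eliminated; the stereocentre is untouched.

Step 5
Reactants: 7 ethyl 4-(benzyloxy)-3-oxobutanoate
Product: 8 ethyl (R)-4-(benzyloxy)-3-hydroxybutanoate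
Conditions: H2 (4 atm), RuCl2[(S)-BINAP] (cat.), EtOH, 100 °C
Reagents that add atoms: none
Why: Noyori asymmetric hydrogenation of a β-keto ester: ketone and ester chelate ruthenium and the (S)-BINAP ligand directs hydride to one face, in the same facial sense as for simple acetoacetates; the descriptor is (R) because CH2OBn outranks CH2CO2Et. The homogeneous catalyst does not cleave the benzyl ether, and the elevated temperature suppresses the competing ether-directed pathway.

Step 6
Reactants: 8 ethyl (R)-4-(benzyloxy)-3-hydroxybutanoate
Product: 9 benzyl (R)-4-(benzyloxy)-3-hydroxybutanoate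
Conditions: BnOH, Ti(OiPr)4 (cat.), PhMe, 100 °C, ethanol distilled off
Reagents that add atoms: benzyl alcohol, OCc1ccccc1
Why: Titanate-catalysed transesterification under neutral conditions, driven by removal of ethanol; β-hydroxy esters undergo this exchange without elimination or retro-aldol cleavage, and the stereocentre is not involved. The benzyl ester lets the carboxyl be released by hydrogenolysis in the last step.

Step 7
Reactants: 10 methyl (S)-3-hydroxybutanoate
Product: 11 methyl (S)-3-(benzyloxy)butanoate
Conditions: BnOC(=NH)CCl3, TfOH (cat.), cyclohexane/CH2Cl2, rt
Reagents that add atoms: benzyl 2,2,2-trichloroacetimidate, N=C(OCc1ccccc1)C(Cl)(Cl)Cl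
Why: Acid-catalysed O-benzylation with the trichloroacetimidate, which avoids the base that would cause retro-aldol cleavage or elimination of a β-hydroxy ester. The C–O bond of the stereocentre is not broken, so (S) is kept.

Step 8
Reactants: 11 methyl (S)-3-(benzyloxy)butanoate
Product: 12 (S)-3-(benzyloxy)butanoic acid
Conditions: LiOH, THF/H2O, 0 °C to rt; then 1 M HCl
Reagents that add atoms: lithium hydroxide, [Li+].[OH-]
Why: Saponification of the methyl ester at low temperature; benzyloxide is a poor leaving group, so β-elimination should not compete, and acidification gives the free acid.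

Step 9
Reactants: 12 (S)-3-(benzyloxy)butanoic acid; 13 tert-butyl (R)-3-hydroxybutanoate
Product: 14 tert-butyl (R)-3-{[(S)-3-(benzyloxy)butanoyl]oxy}butanoate
Conditions: DCC, DMAP (cat.), CH2Cl2, 0 °C to rt
Reagents that add atoms: none
Why: Steglich esterification (carbodiimide activation, acyl transfer through the acylpyridinium ion) of a secondary alcohol; the alcohol C–O bond is retained, so both stereocentres are unchanged. The tert-butyl ester is inert to these conditions.

Step 10
Reactants: 14 tert-butyl (R)-3-{[(S)-3-(benzyloxy)butanoyl]oxy}butanoate
Product: 15 (R)-3-{[(S)-3-(benzyloxy)butanoyl]oxy}butanoic acid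
Conditions: TFA, CH2Cl2, 0 °C to rt
Reagents that add atoms: none
Why: Acidolysis of the tert-butyl ester by alkyl–oxygen cleavage with loss of isobutene; the secondary alkyl ester and the benzyl ether are stable to this acid at room temperature.

Step 11
Reactants: 6 (R)-2,2-dimethyl-6-[2,4-dioxo-6-(triethylsilyloxy)heptyl]-4H-1,3-dioxin-4-one; 9 benzyl (R)-4-(benzyloxy)-3-hydroxybutanoate
Product: 18 benzyl (R)-4-(benzyloxy)-3-({2,4-dihydroxy-6-[(R)-2-(triethylsilyloxy)propyl]benzoyl}oxy)butanoate, via acylketene 16 (not isolated), via trioxo ester 17 (not isolated)
Conditions: PhMe, 110 °C; then Cs2CO3, CH2Cl2/i-PrOH, 0 °C to rt; AcOH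
Reagents that add atoms: none
Why: At 110 °C the dioxinone ring of 6 undergoes a retro-hetero-Diels–Alder reaction ([4+2] cycloreversion) that expels acetone and leaves acylketene 16, whose sp carbon is attacked by the secondary hydroxyl of 9 with help from the neighbouring acyl oxygen, so the congested ester C–O bond of 17 forms under neutral conditions and with retention at the carbinol carbon of 9, whose C–O bond is never broken. Carbonate then enolises the chain, and C2 of 17 (between the ester and the 3-ketone) adds to the C7 ketone in an intramolecular aldol reaction, a 6-exo-trig closure that forms the only new ring; loss of water and enolisation of the 3- and 5-ketones give the benzene ring, in which C2 and C7 of the chain are C1 and C6 of the benzoate. The closest known reaction type is the thermolysis of diketo-dioxinones in the presence of alcohols followed by base-induced aldol aromatisation of the resulting 3,5,7-trioxo esters to resorcylates, the laboratory counterpart of tetraketide aromatisation. No stereocentre is formed, and both existing ones are spectators, the one in the chain being separated from the enolisable carbons by a methylene group that ends as the benzylic CH2. The step needs chemoselectivity for carbon–carbon aldol closure over the other modes open to such a chain (O-cyclisation to a pyranone, Claisen closure of C6 onto the ester with loss of 9, and loss of triethylsilanol from the β-silyloxy ketone); the doubly activated C2 methylene, the six-membered transition state and the higher electrophilicity of a ketone over an ester favour the aldol path under carbonate at or below room temperature, whereas pyranone formation needs acid or heat without base and Claisen closure needs alkoxide strength. Capture of 16 by 9 has to outrun intramolecular O-acylation, which is addressed by having 9 present in slight excess from the start of heating. The benzyl ester, benzyl ether and silyl ether are inert to neutral toluene at reflux and to carbonate.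

Step 12
Reactants: 18 benzyl (R)-4-(benzyloxy)-3-({2,4-dihydroxy-6-[(R)-2-(triethylsilyloxy)propyl]benzoyl}oxy)butanoate
Product: 19 benzyl (R)-4-(benzyloxy)-3-({4-(benzyloxy)-2-hydroxy-6-[(R)-2-(triethylsilyloxy)propyl]benzoyl}oxy)butanoate
Conditions: BnBr (1.1 equiv), K2CO3, acetone, rt
Reagents that add atoms: benzyl bromide, BrCc1ccccc1
Why: Williamson etherification of the more acidic phenol: the 4-hydroxyl, para to the ester, is deprotonated and alkylated, while the 2-hydroxyl is held in a hydrogen bond to the ester carbonyl and reacts much more slowly. Carbonate at room temperature is too weak to enolise the benzyl ester, so the 3-aroyloxy group should not be eliminated, and the silyl ether still shields the side-chain oxygen from the aryl ester.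

Step 13
Reactants: 19 benzyl (R)-4-(benzyloxy)-3-({4-(benzyloxy)-2-hydroxy-6-[(R)-2-(triethylsilyloxy)propyl]benzoyl}oxy)butanoate
Product: 20 benzyl (R)-4-(benzyloxy)-3-({4-(benzyloxy)-2-hydroxy-6-[(R)-2-hydroxypropyl]benzoyl}oxy)butanoate
Conditions: HF·pyridine, pyridine, THF, 0 °C
Reagents that add atoms: none
Why: Fluoride-induced cleavage of the Si–O bond under pyridine-buffered conditions, to which esters and benzyl ethers are inert. The near-neutral medium and low temperature are chosen so that the freed hydroxyl does not attack the aryl ester; 20 is used at once.

Step 14
Reactants: 20 benzyl (R)-4-(benzyloxy)-3-({4-(benzyloxy)-2-hydroxy-6-[(R)-2-hydroxypropyl]benzoyl}oxy)butanoate; 15 (R)-3-{[(S)-3-(benzyloxy)butanoyl]oxy}butanoic acid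
Product: 21 benzyl (R)-4-(benzyloxy)-3-({4-(benzyloxy)-6-[(R)-2-({(R)-3-[(S)-3-(benzyloxy)butanoyloxy]butanoyl}oxy)propyl]-2-hydroxybenzoyl}oxy)butanoate
Conditions: DCC, DMAP (cat.), CH2Cl2, 0 °C to rt
Reagents that add atoms: none
Why: Steglich esterification of the unhindered carboxyl of 15 with the secondary side-chain hydroxyl, with retention at the carbinol carbon. The 2-hydroxyl is a poor nucleophile because of its hydrogen bond to the ester and its ortho neighbours, and activated 3-acyloxybutanoic acids couple under carbodiimide or acid chloride activation without elimination when kept cold.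

Step 15
Reactants: 21 benzyl (R)-4-(benzyloxy)-3-({4-(benzyloxy)-6-[(R)-2-({(R)-3-[(S)-3-(benzyloxy)butanoyloxy]butanoyl}oxy)propyl]-2-hydroxybenzoyl}oxy)butanoate
Product: 22 (R)-3-({2,4-dihydroxy-6-[(R)-2-({(R)-3-[(S)-3-hydroxybutanoyloxy]butanoyl}oxy)propyl]benzoyl}oxy)-4-hydroxybutanoic acid
Conditions: H2 (1 atm), Pd(OH)2/C, EtOAc, rt
Reagents that add atoms: none
Why: Hydrogenolysis over palladium cleaves the four O–benzyl bonds (aryl ether, primary and secondary alkyl ethers, benzyl ester) and should leave the three ester links, the arene and all stereocentres untouched. The neutral, aprotic medium is chosen to avoid acyl migration to the freed primary hydroxyl, γ-lactonisation and β-elimination.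

## Compound list

1 | methyl (R)-3-hydroxybutanoate | C[C@@H](O)CC(=O)OC | starting material
2 | methyl (R)-3-(triethylsilyloxy)butanoate | C[C@@H](O[Si](CC)(CC)CC)CC(=O)OC | intermediate
3 | (R)-N-methoxy-N-methyl-3-(triethylsilyloxy)butanamide | C[C@@H](O[Si](CC)(CC)CC)CC(=O)N(C)OC | intermediate
4 | 2,2,6-trimethyl-4H-1,3-dioxin-4-one | CC1=CC(=O)OC(C)(C)O1 | starting material
5 | 2,2-dimethyl-6-(2-oxopropyl)-4H-1,3-dioxin-4-one | CC(=O)CC1=CC(=O)OC(C)(C)O1 | intermediate
6 | (R)-2,2-dimethyl-6-[2,4-dioxo-6-(triethylsilyloxy)heptyl]-4H-1,3-dioxin-4-one | CC[Si](CC)(CC)O[C@H](C)CC(=O)CC(=O)CC1=CC(=O)OC(C)(C)O1 | intermediate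
7 | ethyl 4-(benzyloxy)-3-oxobutanoate | CCOC(=O)CC(=O)COCc1ccccc1 | starting material
8 | ethyl (R)-4-(benzyloxy)-3-hydroxybutanoate | CCOC(=O)C[C@@H](O)COCc1ccccc1 | intermediate
9 | benzyl (R)-4-(benzyloxy)-3-hydroxybutanoate | O[C@@H](COCc1ccccc1)CC(=O)OCc1ccccc1 | intermediate
10 | methyl (S)-3-hydroxybutanoate | C[C@H](O)CC(=O)OC | starting material
11 | methyl (S)-3-(benzyloxy)butanoate | C[C@H](OCc1ccccc1)CC(=O)OC | intermediate
12 | (S)-3-(benzyloxy)butanoic acid | C[C@H](OCc1ccccc1)CC(=O)O | intermediate
13 | tert-butyl (R)-3-hydroxybutanoate | C[C@@H](O)CC(=O)OC(C)(C)C | starting material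
14 | tert-butyl (R)-3-{[(S)-3-(benzyloxy)butanoyl]oxy}butanoate | C[C@H](OCc1ccccc1)CC(=O)O[C@H](C)CC(=O)OC(C)(C)C | intermediate
15 | (R)-3-{[(S)-3-(benzyloxy)butanoyl]oxy}butanoic acid | C[C@H](OCc1ccccc1)CC(=O)O[C@H](C)CC(=O)O | intermediate
16 | (R)-3,5,7-trioxo-9-(triethylsilyloxy)dec-1-en-1-one (acylketene) | CC[Si](CC)(CC)O[C@H](C)CC(=O)CC(=O)CC(=O)C=C=O | intermediate (not isolated)
17 | benzyl (R)-4-(benzyloxy)-3-{[(R)-3,5,7-trioxo-9-(triethylsilyloxy)decanoyl]oxy}butanoate (trioxo ester) | CC[Si](CC)(CC)O[C@H](C)CC(=O)CC(=O)CC(=O)CC(=O)O[C@@H](COCc1ccccc1)CC(=O)OCc1ccccc1 | intermediate (not isolated)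
18 | benzyl (R)-4-(benzyloxy)-3-({2,4-dihydroxy-6-[(R)-2-(triethylsilyloxy)propyl]benzoyl}oxy)butanoate | CC[Si](CC)(CC)O[C@H](C)Cc1cc(O)cc(O)c1C(=O)O[C@@H](COCc2ccccc2)CC(=O)OCc2ccccc2 | intermediate
19 | benzyl (R)-4-(benzyloxy)-3-({4-(benzyloxy)-2-hydroxy-6-[(R)-2-(triethylsilyloxy)propyl]benzoyl}oxy)butanoate | CC[Si](CC)(CC)O[C@H](C)Cc1cc(OCc2ccccc2)cc(O)c1C(=O)O[C@@H](COCc2ccccc2)CC(=O)OCc2ccccc2 | intermediate
20 | benzyl (R)-4-(benzyloxy)-3-({4-(benzyloxy)-2-hydroxy-6-[(R)-2-hydroxypropyl]benzoyl}oxy)butanoate | C[C@@H](O)Cc1cc(OCc2ccccc2)cc(O)c1C(=O)O[C@@H](COCc2ccccc2)CC(=O)OCc2ccccc2 | intermediate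
21 | benzyl (R)-4-(benzyloxy)-3-({4-(benzyloxy)-6-[(R)-2-({(R)-3-[(S)-3-(benzyloxy)butanoyloxy]butanoyl}oxy)propyl]-2-hydroxybenzoyl}oxy)butanoate | C[C@H](OCc1ccccc1)CC(=O)O[C@H](C)CC(=O)O[C@H](C)Cc1cc(OCc2ccccc2)cc(O)c1C(=O)O[C@@H](COCc2ccccc2)CC(=O)OCc2ccccc2 | intermediate
22 | (R)-3-({2,4-dihydroxy-6-[(R)-2-({(R)-3-[(S)-3-hydroxybutanoyloxy]butanoyl}oxy)propyl]benzoyl}oxy)-4-hydroxybutanoic acid | C[C@H](O)CC(=O)O[C@H](C)CC(=O)O[C@H](C)Cc1cc(O)cc(O)c1C(=O)O[C@@H](CO)CC(=O)O | target

## Step count and least certain steps

Total step count: 15. Longest linear sequence: 8 steps (1, 2, 4, 11, 12, 13, 14, 15).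

**Step 11 (key step).** Three processes may go wrong. Capture of the ketene by the hindered secondary hydroxyl may be outrun by intramolecular O-acylation of the chain's own enol (pyranone formation). In the base stage, triethylsilanol may be lost from the β-silyloxy ketone. The aldol adduct may fail to dehydrate without acid strong enough to cleave the silyl ether. The fallback sets out from 6 and comes back at 18, forming the same two bonds in reverse order. Triethylamine in CH2Cl2 should close 6 itself, by aldol condensation of the dioxinone C5 onto the outer ketone with the dioxinone ring kept, to (R)-7-hydroxy-2,2-dimethyl-5-[2-(triethylsilyloxy)propyl]-4H-1,3-benzodioxin-4-one F1. Irradiation of F1 near 300 nm in CH2Cl2 in the presence of 9 then releases a quinone ketene that 9 captures to give 18. Both stages are known reaction types, and the ester still forms from a ketene under neutral conditions.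

**Step 4.** The dianion may deprotonate the Weinreb amide at its α-carbon instead of adding to it, which would be followed by loss of silanolate. The sensitive diketo-dioxinone may also aromatise by self-condensation during work-up. The fallback sets out from 2 and 5 and comes back at 6. Reduction of 2 with iBu2AlH at −78 °C gives (R)-3-(triethylsilyloxy)butanal F2. The dianion of 5 adds to this far more electrophilic partner at −78 °C to give 6-[(6R)-4-hydroxy-2-oxo-6-(triethylsilyloxy)heptyl]-2,2-dimethyl-4H-1,3-dioxin-4-one F3 as a mixture of carbinol epimers. Oxidation with Dess–Martin periodinane converges both epimers on 6.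

**Step 13.** Once the side-chain hydroxyl is free, six-membered transesterification onto the aryl ester (closure to the 3-methylisochromanone with expulsion of 9) may set in on work-up or storage. The fallback sets out from 19 and comes back at 21 without ever liberating the hydroxyl. Acid 15 is converted with oxalyl chloride and catalytic DMF into (R)-3-{[(S)-3-(benzyloxy)butanoyl]oxy}butanoyl chloride F4. A Lewis acid catalyst (ZnCl2) then effects direct acylative cleavage of the triethylsilyl ether of 19 by F4, a known way of turning silyl ethers into esters.

**Step 14.** The activated 3-acyloxy acid may undergo base-induced β-elimination to a crotonate, and slow coupling would give the hydroxyl of 20 time to lactonise or the 2-hydroxyl time to be acylated. The fallback sets out from 20 and comes back at 21, growing the chain one unit at a time with acids that carry poorer β-leaving groups. Saponification of 2 (LiOH, 0 °C) gives (R)-3-(triethylsilyloxy)butanoic acid F5. Carbodiimide coupling of F5 with 20 gives benzyl (R)-4-(benzyloxy)-3-({4-(benzyloxy)-2-hydroxy-6-[(R)-2-{[(R)-3-(triethylsilyloxy)butanoyl]oxy}propyl]benzoyl}oxy)butanoate F6. Buffered HF·pyridine gives benzyl (R)-4-(benzyloxy)-3-({4-(benzyloxy)-2-hydroxy-6-[(R)-2-{[(R)-3-hydroxybutanoyl]oxy}propyl]benzoyl}oxy)butanoate F7, and a second carbodiimide coupling with 12 gives 21.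

**Step 15.** Cleavage of the two aliphatic benzyl ethers may lag behind the aryl ether and the ester. During the long exposure, 1,2-acyl migration to the freed primary hydroxyl or γ-lactonisation of the hydroxy acid on the catalyst surface may occur. The fallback sets out from 21 and comes back at 22 by a different cleavage mechanism. BCl3 with pentamethylbenzene in CH2Cl2 at −78 °C transfers the benzyl groups as cations to the arene scavenger in minutes at a temperature where the esters should be inert, followed by a cold methanol quench. No new compound lies on this way.

## Further compounds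

F1 | step 11 | (R)-7-hydroxy-2,2-dimethyl-5-[2-(triethylsilyloxy)propyl]-4H-1,3-benzodioxin-4-one | CC[Si](CC)(CC)O[C@H](C)Cc1cc(O)cc2OC(C)(C)OC(=O)c12
F2 | step 4 | (R)-3-(triethylsilyloxy)butanal | C[C@@H](O[Si](CC)(CC)CC)CC=O
F3 | step 4 | 6-[(6R)-4-hydroxy-2-oxo-6-(triethylsilyloxy)heptyl]-2,2-dimethyl-4H-1,3-dioxin-4-one (both epimers at the carbinol carbon) | CC[Si](CC)(CC)O[C@H](C)CC(O)CC(=O)CC1=CC(=O)OC(C)(C)O1
F4 | step 13 | (R)-3-{[(S)-3-(benzyloxy)butanoyl]oxy}butanoyl chloride | C[C@H](OCc1ccccc1)CC(=O)O[C@H](C)CC(Cl)=O
F5 | step 14 | (R)-3-(triethylsilyloxy)butanoic acid | C[C@@H](O[Si](CC)(CC)CC)CC(=O)O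
F6 | step 14 | benzyl (R)-4-(benzyloxy)-3-({4-(benzyloxy)-2-hydroxy-6-[(R)-2-{[(R)-3-(triethylsilyloxy)butanoyl]oxy}propyl]benzoyl}oxy)butanoate | C[C@@H](O[Si](CC)(CC)CC)CC(=O)O[C@H](C)Cc1cc(OCc2ccccc2)cc(O)c1C(=O)O[C@@H](COCc2ccccc2)CC(=O)OCc2ccccc2
F7 | step 14 | benzyl (R)-4-(benzyloxy)-3-({4-(benzyloxy)-2-hydroxy-6-[(R)-2-{[(R)-3-hydroxybutanoyl]oxy}propyl]benzoyl}oxy)butanoate | C[C@@H](O)CC(=O)O[C@H](C)Cc1cc(OCc2ccccc2)cc(O)c1C(=O)O[C@@H](COCc2ccccc2)CC(=O)OCc2ccccc2
F0 | step 15 | none | none
A1 | alternative 1 | trans-2,5-dimethylcyclohexane-1,4-dione (meso) | C[C@@H]1CC(=O)[C@@H](C)CC1=O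
A2 | alternative 1 | meso-(4S,8R)-4,8-dimethyl-1,5-dioxocane-2,6-dione | C[C@H]1CC(=O)O[C@H](C)CC(=O)O1
A3 | alternative 2 | 3,5-bis(benzyloxy)-2-iodophenyl trifluoromethanesulfonate | FC(F)(F)S(=O)(=O)Oc1cc(OCc2ccccc2)cc(OCc2ccccc2)c1I
A4 | alternative 2 | (R)-tert-butyl{[4-methoxy-4-(trimethylsilyloxy)but-3-en-2-yl]oxy}dimethylsilane (ketene silyl acetal, alkene geometry not specified) | COC(O[Si](C)(C)C)=C[C@@H](C)O[Si](C)(C)C(C)(C)C
A5 | alternative 2 | 3,5-bis(benzyloxy)-8-[(R)-1-(tert-butyldimethylsilyloxy)ethyl]bicyclo[4.2.0]octa-1,3,5-trien-7-one (both epimers at C8) | O=C1C([C@@H](C)O[Si](C)(C)C(C)(C)C)c2cc(OCc3ccccc3)cc(OCc3ccccc3)c12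
A6 | alternative 3 | (R)-1-[3,5-bis(benzyloxy)phenyl]propan-2-ol | C[C@@H](O)Cc1cc(OCc2ccccc2)cc(OCc2ccccc2)c1
A7 | alternative 3 | (R)-2-methyloxirane | C[C@@H]1CO1
A8 | alternative 3 | (R)-1-[3,5-bis(benzyloxy)phenyl]propan-2-yl (R)-3-hydroxybutanoate | C[C@@H](O)CC(=O)O[C@H](C)Cc1cc(OCc2ccccc2)cc(OCc2ccccc2)c1
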